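## Retrosynthetic overview

1. Lower unit (rings D, F, E): no ring bond is cut. Kaempferol 1 is taken back in oxidation state only, through flav-2-ene-3,4-diol 2 to pelargonidin chloride 3, then by two hydride transfers (enol 4, flavan-3-one 5) to (−)-epiafzelechin 6. This copies flavylium formation and anthocyanidin reductase.
2. Upper unit: the only ring made in the route is ring C, cut at O1–C2 back to open-chain isoliquiritigenin 7. Closure is the reversible oxa-Michael addition of chalcone isomerase and gives liquiritigenin 8.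
3. C2 is fixed by running that closure under dynamic kinetic resolution: only (2S)-8 is reduced, to cis-flavan-4-ol 9 (flavanone 4-reductase step).
4. The C4(upper)–C6(lower) bond is cut in the same flask: 9 ionises to quinone methide 10, which 6 attacks trans to the 2-aryl group to give target 11.
5. Ring order: A, B, D, E and F are bought; ring C is formed last, directly before the interflavan bond.

Assumption: kaempferol 1 and isoliquiritigenin 7 are bought as bulk catalogue flavonoids; the SMILES is read as (2S,4R) in the upper unit (2,4-trans, "4β→6") and (2R,3R) in the lower unit (2,3-cis).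

## Route

Step 1
Reactants: 1 kaempferol
Product: 3 pelargonidin chloride, via flav-2-ene-3,4-diol 2 (not isolated)
Conditions: Zn(Hg) (10 equiv), 3% HCl in MeOH, 25 °C, 20 min; filter off the metal; filtrate stirred in air 1 h; precipitation with Et2O
Reagents that add atoms: hydrogen chloride, Cl
Why: Dissolving-metal reduction of the pyranone carbonyl gives diol 2, which loses water in HCl to the aromatic flavylium ion (the classical flavonol-to-anthocyanidin reduction); no stereocentre remains in 3.

Step 2
Reactants: 3 pelargonidin chloride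
Product: 6 (−)-epiafzelechin, via enol 4 (not isolated), via flavan-3-one 5 (not isolated)
Conditions: RuCl(p-cymene)[threo-TsNCH(Ph)CH(Ph)NH2] (2 mol%, enantiomer chosen for the (2R,3R)-alcohol), HCO2H/Et3N 5:2 (10 equiv HCO2H), degassed DMF, 30 °C, 24 h, Ar; Sephadex LH-20 (EtOH)
Reagents that add atoms: none
Why: Proposed new method: the Ru hydride (Noyori–Ikariya asymmetric transfer hydrogenation) first adds H− to C4 of the flavylium ion, as NADPH does in anthocyanidin reductase and as borohydrides do with flavylium salts, giving enol 4, which ketonises to the alpha-aryloxy ketone 5; 5 epimerises at C2 through 4 faster than it is reduced (dynamic kinetic resolution), and the chosen catalyst enantiomer, with the bulky C2 turned away from the p-cymene ligand, delivers H− to C3 of the (2R)-ketone anti to the 2-aryl group, which sets 3R and with it the 2,3-cis (2R,3R) pair; the closest known reactions are transfer-hydrogenation dynamic kinetic resolutions of 2-substituted cyclic ketones to cis alcohols and hydride reductions of flavylium salts to flavenes.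

Step 3
Reactants: 7 isoliquiritigenin; 6 (−)-epiafzelechin
Product: 11 (2R,3R)-2-(4-hydroxyphenyl)-6-[(2S,4R)-7-hydroxy-2-(4-hydroxyphenyl)chroman-4-yl]chromane-3,5,7-triol (target), via (2S)-liquiritigenin 8 (not isolated), via flavan-4-ol 9 (not isolated), via quinone methide 10 (not isolated)
Conditions: one flask, Ar: a) 7, HCO2H (5 equiv), Et3N (6 equiv), H2O/MeOH 1:1, 60 °C, 24 h; b) RhCl(C5Me5)[(S,S)-TsNCH(Ph)CH(Ph)NH2] (1 mol%), 45 °C, 48 h; c) 6 (3 equiv), aq. HCl to pH 1.5, 25 °C, 16 h; Sephadex LH-20 (EtOH), then RP-18 HPLC; excess 6 recovered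
Reagents that add atoms: none
Why: Proposed new method: ring C closes by the reversible intramolecular oxa-Michael addition of the 2'-OH to the enone (chalcone isomerase step), and because 8 racemises at pH 8 by retro-oxa-Michael opening (4'-phenoxide quinone methide or chalcone 7) while the (S,S)-Rh hydride reduces only (2S)-8, where its preferred 4S delivery coincides with axial attack giving the 2,4-cis alcohol, the material is funnelled to (2S,4S)-9 (transfer hydrogenation with dynamic kinetic resolution; closest known: kinetic resolution of flavanones by such catalysts and base racemisation of 4'-hydroxyflavanones); acid then ionises 9 to 10 and C6 of 6 adds axially, trans to the equatorial 2-aryl group, fixing 4R (Friedel–Crafts alkylation as in the acid condensation of flavan-4-ols with flavan-3-ols), the 4→8 regioisomer and the 2,4-cis epimers being removed by chromatography.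

## Compound list

1 | kaempferol, 3,5,7-trihydroxy-2-(4-hydroxyphenyl)-4H-chromen-4-one | O=c1c(O)c(-c2ccc(O)cc2)oc2cc(O)cc(O)c12 | starting material
2 | flav-2-ene-3,4-diol, 2-(4-hydroxyphenyl)-4H-chromene-3,4,5,7-tetrol (racemic at C4) | OC1C(O)=C(c2ccc(O)cc2)Oc2cc(O)cc(O)c12 | intermediate
3 | pelargonidin chloride, 3,5,7-trihydroxy-2-(4-hydroxyphenyl)chromenylium chloride | Oc1ccc(cc1)-c1[o+]c2cc(O)cc(O)c2cc1O.[Cl-] | intermediate
4 | enol, 2-(4-hydroxyphenyl)-4H-chromene-3,5,7-triol (flav-2-en-3-ol) | OC1=C(c2ccc(O)cc2)Oc2cc(O)cc(O)c2C1 | intermediate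
5 | flavan-3-one, 5,7-dihydroxy-2-(4-hydroxyphenyl)chroman-3-one (C2 epimerising; the 2R form is reduced) | O=C1Cc2c(O)cc(O)cc2OC1c1ccc(O)cc1 | intermediate
6 | (−)-epiafzelechin, (2R,3R)-2-(4-hydroxyphenyl)chromane-3,5,7-triol (2,3-cis) | O[C@@H]1Cc2c(O)cc(O)cc2O[C@@H]1c1ccc(O)cc1 | intermediate
7 | isoliquiritigenin, (E)-1-(2,4-dihydroxyphenyl)-3-(4-hydroxyphenyl)prop-2-en-1-one | O=C(/C=C/c1ccc(O)cc1)c1ccc(O)cc1O | starting material
8 | (2S)-liquiritigenin, (2S)-7-hydroxy-2-(4-hydroxyphenyl)chroman-4-one (in equilibrium with its 2R enantiomer) | O=C1C[C@@H](c2ccc(O)cc2)Oc2cc(O)ccc12 | intermediate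
9 | flavan-4-ol, (2S,4S)-2-(4-hydroxyphenyl)chromane-4,7-diol (2,4-cis) | O[C@H]1C[C@@H](c2ccc(O)cc2)Oc2cc(O)ccc12 | intermediate
10 | quinone methide, (2S)-2-(4-hydroxyphenyl)-2,3-dihydro-7H-chromen-7-one (its O-protonated form is the flavan-4-yl cation) | O=C1C=CC2=CC[C@@H](c3ccc(O)cc3)OC2=C1 | intermediate
11 | (2R,3R)-2-(4-hydroxyphenyl)-6-[(2S,4R)-7-hydroxy-2-(4-hydroxyphenyl)chroman-4-yl]chromane-3,5,7-triol | Oc1ccc([C@@H]2C[C@@H](c3c(O)cc4c(c3O)C[C@@H](O)[C@@H](c3ccc(O)cc3)O4)c3ccc(O)cc3O2)cc1 | target

## Step count and risks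

Total steps: 3. Longest linear sequence: 3 (1 → 3 → 6 → 11).

Step 3 is the most likely to fail. The Rh hydride may reduce the C=C bond of chalcone 7 instead of waiting for ring closure, and racemisation of 8 may be too slow for a clean dynamic resolution. C8 of 6 is expected to react at least as fast as C6, so 11 may be the minor regioisomer, of the order of 10% from 7. The fallback sets out from 7 and 6 and rejoins the route at 11; it is stepwise, protected and blocked at C8. 7 is benzylated at its two para phenols (BnBr, K2CO3, acetone) to 4,4'-di-O-benzylisoliquiritigenin F3. Ring C is closed with NaOAc in refluxing EtOH to racemic 4',7-di-O-benzylliquiritigenin F4. A non-dynamic kinetic resolution with the same Rh catalyst in HCO2H/Et3N 5:2 and EtOAc, stopped near half conversion, gives (2S,4S)-4',7-di-O-benzylflavan-4-ol F5; the unreacted 2R ketone is recycled with base. In parallel 6 is benzylated at its three phenols (BnBr, K2CO3, DMF) to 5,7,4'-tri-O-benzylepiafzelechin F6 and brominated with N-bromosuccinimide in CH2Cl2 at −78 °C to 8-bromo-5,7,4'-tri-O-benzylepiafzelechin F7, which leaves C6 as the only free position on ring D. BF3·OEt2 in CH2Cl2 at −20 °C joins F5 and F7 to the penta-O-benzyl 8-bromo dimer F8. H2 over Pd(OH)2/C with Et3N in THF/MeOH/H2O then removes the five benzyl groups and the bromine and gives 11.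

Step 2 is next. A second hydride may go to C2 of a protonated enol instead of passing through ketone 5, which would give trans or racemic material. The facial selectivity also rests on a steric model for ketones that carry no aryl group on the carbonyl carbon; the enantiomer of the ligand that delivers the (2R,3R) product is fixed in a first screen. The fallback sets out from 3 and rejoins the route at 6. Hydrogenation of 3 over PtO2 (H2, 1 atm, EtOH) gives racemic 2,3-cis (±)-epiafzelechin F2, which is resolved by preparative chromatography on a cellulose tris(3,5-dimethylphenylcarbamate) phase; the 2R,3R enantiomer is 6.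

Step 1 is known chemistry but low-yielding, because Zn also reduces the flavylium ion once it forms. The fallback sets out from 1 and rejoins the route at 3. Reductive acetylation (Zn, Ac2O, NaOAc, reflux) traps the reduced stage as the air-stable flav-2-ene-3,4-diol pentaacetate F1, which is isolated free of metal; 6 M aq. HCl/AcOH at 60 °C then hydrolyses the esters and ionises C4 to give 3.

## Further compounds

F1 | step 1 | flav-2-ene-3,4-diol pentaacetate, 3,4,5,7-tetraacetoxy-2-(4-acetoxyphenyl)-4H-chromene (racemic at C4) | CC(=O)OC1C(OC(C)=O)=C(c2ccc(OC(C)=O)cc2)Oc2cc(OC(C)=O)cc(OC(C)=O)c12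
F2 | step 2 | (±)-epiafzelechin, racemic 2,3-cis-2-(4-hydroxyphenyl)chromane-3,5,7-triol (both enantiomers shown) | O[C@@H]1Cc2c(O)cc(O)cc2O[C@@H]1c1ccc(O)cc1.O[C@H]1Cc2c(O)cc(O)cc2O[C@H]1c1ccc(O)cc1
F3 | step 3 | 4,4'-di-O-benzylisoliquiritigenin, (E)-1-[4-(benzyloxy)-2-hydroxyphenyl]-3-[4-(benzyloxy)phenyl]prop-2-en-1-one | O=C(/C=C/c1ccc(OCc2ccccc2)cc1)c1ccc(OCc2ccccc2)cc1O
F4 | step 3 | racemic 4',7-di-O-benzylliquiritigenin, 7-(benzyloxy)-2-[4-(benzyloxy)phenyl]chroman-4-one (both enantiomers shown) | O=C1C[C@@H](c2ccc(OCc3ccccc3)cc2)Oc2cc(OCc3ccccc3)ccc12.O=C1C[C@H](c2ccc(OCc3ccccc3)cc2)Oc2cc(OCc3ccccc3)ccc12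
F5 | step 3 | (2S,4S)-4',7-di-O-benzylflavan-4-ol, (2S,4S)-7-(benzyloxy)-2-[4-(benzyloxy)phenyl]chroman-4-ol | O[C@H]1C[C@@H](c2ccc(OCc3ccccc3)cc2)Oc2cc(OCc3ccccc3)ccc12
F6 | step 3 | 5,7,4'-tri-O-benzylepiafzelechin, (2R,3R)-5,7-bis(benzyloxy)-2-[4-(benzyloxy)phenyl]chroman-3-ol | O[C@@H]1Cc2c(OCc3ccccc3)cc(OCc3ccccc3)cc2O[C@@H]1c1ccc(OCc2ccccc2)cc1
F7 | step 3 | 8-bromo-5,7,4'-tri-O-benzylepiafzelechin, (2R,3R)-5,7-bis(benzyloxy)-2-[4-(benzyloxy)phenyl]-8-bromochroman-3-ol | O[C@@H]1Cc2c(OCc3ccccc3)cc(OCc3ccccc3)c(Br)c2O[C@@H]1c1ccc(OCc2ccccc2)cc1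
F8 | step 3 | penta-O-benzyl 8-bromo dimer, (2R,3R)-5,7-bis(benzyloxy)-2-[4-(benzyloxy)phenyl]-6-{(2S,4R)-7-(benzyloxy)-2-[4-(benzyloxy)phenyl]chroman-4-yl}-8-bromochroman-3-ol | c5ccccc5COc1ccc([C@@H]2C[C@@H](c3c(OCc6ccccc6)c(Br)c4c(c3OCc7ccccc7)C[C@@H](O)[C@@H](c3ccc(OCc8ccccc8)cc3)O4)c3ccc(OCc9ccccc9)cc3O2)cc1
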